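**Strategy.** The piperidine ring (N1, C2, C3, C4, C4a, C8a) is read as a masked 2-(1-aminoethyl)furan: C3, C4, C4a and C8a are the four furan carbons, and C3=O and C8a–N arise from its oxidation. A 4-alkyl-4,5,6,7-tetrahydrobenzofuran carrying the cyclohexane and a furfuryl carbamate is therefore built first. An aza-Achmatowicz rearrangement then closes the piperidine last and delivers the C3 ketone, a C4=C4a enone and a C8a N,O-acetal. Two reductions directed by C5 (and a relay methyl at C2) set C8a and C4a; C2 is equilibrated in the free amino ketone and C3 set by L-Selectride. C5 stems from an iridium-catalysed asymmetric hydrogenation, C5′ from (R)-1,2-epoxypentane.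

Key step: step 9

Remark: core atoms are numbered as in decahydroquinoline (N1, C2, C3, C4, C4a, C5–C8, C8a) and the side chain C1′–C8′; the hemiaminal carbon of 18 is left undefined because both epimers converge in step 10.

Step 1
Reactants: 1 (2R)-2-propyloxirane [(R)-1,2-epoxypentane]; 2 allylmagnesium bromide
Product: 3 (4R)-oct-7-en-4-ol
Conditions: CuI (10 mol %), THF/Et2O, −40 → 0 °C; aq. NH4Cl
Reagents that add atoms: none
Why: Copper-catalysed SN2 ring opening of the terminal epoxide by the allyl Grignard reagent occurs at the unsubstituted CH2, so the stereocentre of 1 is untouched and becomes C5′ (R) of the target.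

Step 2
Reactants: 3 (4R)-oct-7-en-4-ol
Product: 4 tert-butyl{[(4R)-oct-7-en-4-yl]oxy}diphenylsilane
Conditions: TBDPSCl, imidazole, DMF, 23 °C
Reagents that add atoms: tert-butyl(chloro)diphenylsilane, CC(C)(C)[Si](Cl)(c1ccccc1)c1ccccc1
Why: Imidazole-promoted silylation of the secondary alcohol; the tert-butyldiphenylsilyl ether is chosen because it should tolerate the later HCl, BF3, peracid, hydrogenation and hydride steps.

Step 3
Reactants: 5 6,7-dihydro-1-benzofuran-4(5H)-one
Product: 6 6,7-dihydro-1-benzofuran-4-yl trifluoromethanesulfonate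
Conditions: KHMDS, THF, −78 °C; PhNTf2, −78 → 0 °C
Reagents that add atoms: N-phenylbis(trifluoromethanesulfonimide), O=S(=O)(N(c1ccccc1)S(=O)(=O)C(F)(F)F)C(F)(F)F
Why: Kinetic deprotonation at C5 (the only enolisable position) and O-sulfonylation of the potassium enolate give the alkenyl triflate (enol triflate formation).

Step 4
Reactants: 4 tert-butyl{[(4R)-oct-7-en-4-yl]oxy}diphenylsilane; 6 6,7-dihydro-1-benzofuran-4-yl trifluoromethanesulfonate
Product: 8 4-[(5R)-5-(tert-butyldiphenylsilyloxy)octyl]-6,7-dihydro-1-benzofuran, via B-alkyl-9-BBN borane 7 (not isolated)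
Conditions: 9-BBN-H, THF, 0 → 23 °C; then 6, Pd(dppf)Cl2 (5 mol %), K3PO4 (3 M aq.), DMF/THF, 50 °C
Reagents that add atoms: none
Why: Anti-Markovnikov hydroboration of the terminal alkene followed by B-alkyl Suzuki–Miyaura cross-coupling with the alkenyl triflate joins side chain and bicyclic furan at the future C5.

Step 5
Reactants: 8 4-[(5R)-5-(tert-butyldiphenylsilyloxy)octyl]-6,7-dihydro-1-benzofuran
Product: 9 (4S)-4-[(5R)-5-(tert-butyldiphenylsilyloxy)octyl]-4,5,6,7-tetrahydro-1-benzofuran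
Conditions: H2 (50 bar), [Ir(cod)(L)]BArF (1 mol %; L = (S)-4-tert-butyl-2-[2-(di-o-tolylphosphanyl)phenyl]-4,5-dihydrooxazole, BArF = B[3,5-(CF3)2C6H3]4), CH2Cl2, 25 °C
Reagents that add atoms: none
Why: Iridium N,P-ligand-catalysed asymmetric hydrogenation of an unfunctionalised, aryl-conjugated cyclic trisubstituted alkene (the 1-alkyl-3,4-dihydronaphthalene substrate class) should reduce only the C4=C5 bond, the catalyst (ligand antipode chosen for the S product) setting C4 of the benzofuran, which is C5 of the target, independently of the remote carbinol centre.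

Step 6
Reactants: 10 (S)-2-methylpropane-2-sulfinamide; 11 acetaldehyde
Product: 12 (S)-N-[(E)-ethylidene]-2-methylpropane-2-sulfinamide
Conditions: CuSO4 (anhydrous), CH2Cl2, 23 °C
Reagents that add atoms: none
Why: Dehydrative condensation of the sulfinamide with the aldehyde gives the E-configured N-sulfinyl aldimine (sulfinimine formation).

Step 7
Reactants: 9 (4S)-4-[(5R)-5-(tert-butyldiphenylsilyloxy)octyl]-4,5,6,7-tetrahydro-1-benzofuran; 12 (S)-N-[(E)-ethylidene]-2-methylpropane-2-sulfinamide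
Product: 15 (S)-N-[(1S)-1-{(4S)-4-[(5R)-5-(tert-butyldiphenylsilyloxy)octyl]-4,5,6,7-tetrahydro-1-benzofuran-2-yl}ethyl]-2-methylpropane-2-sulfinamide, via 2-furyllithium 13 (not isolated), via 2-furylmagnesium bromide 14 (not isolated)
Conditions: n-BuLi, Et2O, 0 → 23 °C; MgBr2·OEt2, 0 °C; then 12, toluene, −78 → −20 °C
Reagents that add atoms: none
Why: The only free furan α-position is lithiated, and after transmetalation the furyl Grignard adds to the C=N bond of the N-tert-butanesulfinyl imine through the six-membered magnesium-chelated chair transition state, in which the (S)-sulfinyl group should deliver the furyl group to the face that gives the (1S) amine carbon (the relay configuration at C2), the less basic magnesium reagent sparing the acidic α-protons of the aldimine.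

Step 8
Reactants: 15 the (S,1S)-sulfinamide
Product: 17 benzyl N-[(1S)-1-{(4S)-4-[(5R)-5-(tert-butyldiphenylsilyloxy)octyl]-4,5,6,7-tetrahydro-1-benzofuran-2-yl}ethyl]carbamate, via amine hydrochloride 16 (not isolated)
Conditions: HCl (4 M in dioxane), MeOH, 0 °C; concentrate; CbzCl, NaHCO3, THF/H2O, 0 → 23 °C
Reagents that add atoms: benzyl chloroformate, O=C(Cl)OCc1ccccc1
Why: Acidic methanolysis cleaves the N–S bond without touching the silyl ether or the furan, and Schotten–Baumann acylation of the liberated amine gives the carbamate needed as N–H nucleophile and A(1,3)-strain element in steps 9–11.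

Step 9
Reactants: 17 the benzyl furfuryl carbamate
Product: 18 benzyl (2S,5S)-8a-hydroxy-2-methyl-3-oxo-5-[(5R)-5-(tert-butyldiphenylsilyloxy)octyl]-3,5,6,7,8,8a-hexahydroquinoline-1(2H)-carboxylate (both C8a epimers)
Conditions: mCPBA, CH2Cl2, 0 °C
Reagents that add atoms: 3-chloroperbenzoic acid, OOC(=O)c1cccc(Cl)c1
Why: The peracid epoxidises the electron-rich furan, the epoxide collapses to the cis-configured 2-ene-1,4-dione, and the carbamate N–H adds to the ketone that was the oxygen-bearing ring-fusion carbon of the furan, which is the aza-Achmatowicz rearrangement (oxidative ring expansion of furfuryl amine derivatives to 6-hydroxy-2H-pyridin-3(6H)-ones). The only ring it closes is the piperidine, through the N1–C8a bond by 6-exo-trig addition of nitrogen to the ketone carbonyl; the cyclohexane is already in place and the furan is consumed. The single new stereocentre, the hemiaminal carbon C8a, should form as an anomeric mixture under thermodynamic control, which is of no consequence because C8a becomes planar again in step 10. The step needs chemoselective oxidation of the furan (carbamate, silyl ether and arenes are inert to the peracid at 0 °C), the cis geometry of the enedione (inherited from the ring) so that nitrogen can reach C8a, and retention of the C2 and C5 centres (no base, low temperature).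

Step 10
Reactants: 18 the N,O-hemiacetal
Product: 19 benzyl (2S,5S,8aR)-2-methyl-3-oxo-5-[(5R)-5-(tert-butyldiphenylsilyloxy)octyl]-3,5,6,7,8,8a-hexahydroquinoline-1(2H)-carboxylate
Conditions: Et3SiH, BF3·OEt2, CH2Cl2, −78 → −30 °C
Reagents that add atoms: none
Why: Lewis acid ionisation of the N,O-acetal to the conjugated N-acyliminium ion and hydride transfer from the silane (ionic hydrogenation) should occur at C8a on the face opposite the pseudoaxial C2 methyl (A(1,3) strain with the carbamate) and the pseudoaxial C5 chain (A(1,3) strain with C4–H), which lie on the same face, so H8a is delivered cis to H5 (8aR).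

Step 11
Reactants: 19 the N-Cbz enone
Product: 21 (2R,4aS,5S,8aR)-2-methyl-5-[(5R)-5-(tert-butyldiphenylsilyloxy)octyl]octahydroquinolin-3(2H)-one, via (2S)-amino ketone 20 (not isolated)
Conditions: H2 (1 atm), Pd/C (10 wt %), EtOAc, 23 °C; filter; DBU (0.2 equiv), MeOH, 23 °C, argon
Reagents that add atoms: none
Why: Heterogeneous hydrogenation should add H2 to C4=C4a from the face opposite the C5 chain, C8 and the C2 methyl (setting 4aS, the cis ring fusion and the all-cis cyclohexane) and cleaves the benzyl carbamate, after which base-mediated enolisation of the α-amino ketone equilibrates C2 to the 2R epimer, whose equatorial methyl no longer suffers the syn-diaxial contact with axial C8 that destabilises the 2S epimer 20 (thermodynamic epimerisation).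

Step 12
Reactants: 21 the (2R)-amino ketone
Product: 22 (2R,3R,4aS,5S,8aR)-2-methyl-5-[(5R)-5-(tert-butyldiphenylsilyloxy)octyl]decahydroquinolin-3-ol
Conditions: LiBH(s-Bu)3 (L-Selectride), THF, −78 °C; MeOH/H2O
Reagents that add atoms: none
Why: The bulky trialkylborohydride should attack the ketone from the equatorial direction of the chair with equatorial C2 methyl (as with 2-methylcyclohexanone), giving the axial 3R alcohol cis to the methyl group (diastereoselective ketone reduction).

Step 13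
Reactants: 22 the amino alcohol
Product: 23 tert-butyl (2R,3R,4aS,5S,8aR)-3-hydroxy-2-methyl-5-[(5R)-5-(tert-butyldiphenylsilyloxy)octyl]octahydroquinoline-1(2H)-carboxylate
Conditions: Boc2O, Et3N, THF, 50 °C
Reagents that add atoms: di-tert-butyl dicarbonate, CC(C)(C)OC(=O)OC(=O)OC(C)(C)C
Why: The secondary amine is acylated selectively over the hindered axial alcohol in the absence of an acyl-transfer catalyst (carbamate protection).

Step 14
Reactants: 24 (2E,4E)-octa-2,4-dienal
Product: 25 (2E,4E)-octa-2,4-dienoic acid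
Conditions: NaClO2, NaH2PO4, 2-methylbut-2-ene, t-BuOH/H2O, 0 → 23 °C
Reagents that add atoms: sodium chlorite, [Na+].[O-]Cl=O
Why: Pinnick oxidation converts the dienal into the acid without touching or isomerising the E,E-diene, the hypochlorite being scavenged by the alkene additive.

Step 15
Reactants: 25 (2E,4E)-octa-2,4-dienoic acid; 23 the N-Boc amino alcohol
Product: 27 tert-butyl (2R,3R,4aS,5S,8aR)-2-methyl-3-[(2E,4E)-octa-2,4-dienoyloxy]-5-[(5R)-5-(tert-butyldiphenylsilyloxy)octyl]octahydroquinoline-1(2H)-carboxylate, via mixed anhydride 26 (not isolated)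
Conditions: 2,4,6-Cl3C6H2COCl, Et3N, toluene, 23 °C; then 23, DMAP, toluene, 23 → 40 °C
Reagents that add atoms: none
Why: Yamaguchi esterification via the mixed 2,4,6-trichlorobenzoic anhydride and DMAP should acylate the hindered axial C3 hydroxyl, the amine and the side-chain carbinol being masked.

Step 16
Reactants: 27 the N-Boc silyl ether ester
Product: 29 (2R,3R,4aS,5S,8aR)-5-[(5R)-5-hydroxyoctyl]-2-methyldecahydroquinolin-3-yl (2E,4E)-octa-2,4-dienoate (target), via ammonium trifluoroacetate 28 (not isolated)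
Conditions: TFA/CH2Cl2 (1:4), 0 °C; evaporate; HF·pyridine, THF, 0 → 23 °C; cold aq. NaHCO3
Reagents that add atoms: none
Why: Acidolysis removes the tert-butyl carbamate and fluoride (as HF·pyridine) cleaves the silyl ether while the nitrogen stays protonated, which should suppress O-to-N acyl migration until the cold bicarbonate work-up liberates the target (global deprotection).

**Compound list**

1 | (2R)-2-propyloxirane | CCC[C@@H]1CO1 | starting material
2 | allylmagnesium bromide | C=CC[Mg]Br | starting material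
3 | (4R)-oct-7-en-4-ol | C=CCC[C@H](O)CCC | intermediate
4 | tert-butyl{[(4R)-oct-7-en-4-yl]oxy}diphenylsilane | C=CCC[C@H](O[Si](c1ccccc1)(c1ccccc1)C(C)(C)C)CCC | intermediate
5 | 6,7-dihydro-1-benzofuran-4(5H)-one | O=C1CCCc2occc12 | starting material
6 | 6,7-dihydro-1-benzofuran-4-yl trifluoromethanesulfonate | O=S(=O)(OC1=CCCc2occc12)C(F)(F)F | intermediate
7 | 9-[(5R)-5-(tert-butyldiphenylsilyloxy)octyl]-9-borabicyclo[3.3.1]nonane | B1(CCCC[C@H](O[Si](c3ccccc3)(c4ccccc4)C(C)(C)C)CCC)C2CCCC1CCC2 | intermediate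
8 | 4-[(5R)-5-(tert-butyldiphenylsilyloxy)octyl]-6,7-dihydro-1-benzofuran | c1cc2C(CCCC[C@H](O[Si](c3ccccc3)(c4ccccc4)C(C)(C)C)CCC)=CCCc2o1 | intermediate
9 | (4S)-4-[(5R)-5-(tert-butyldiphenylsilyloxy)octyl]-4,5,6,7-tetrahydro-1-benzofuran | c1cc2[C@@H](CCCC[C@H](O[Si](c3ccccc3)(c4ccccc4)C(C)(C)C)CCC)CCCc2o1 | intermediate
10 | (S)-2-methylpropane-2-sulfinamide | CC(C)(C)[S@](=O)N | starting material
11 | acetaldehyde | CC=O | starting material
12 | (S)-N-[(E)-ethylidene]-2-methylpropane-2-sulfinamide | CC(C)(C)[S@](=O)/N=C/C | intermediate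
13 | 2-lithio derivative of 9 | [Li]c1cc2[C@@H](CCCC[C@H](O[Si](c3ccccc3)(c4ccccc4)C(C)(C)C)CCC)CCCc2o1 | intermediate
14 | 2-(bromomagnesio) derivative of 9 | Br[Mg]c1cc2[C@@H](CCCC[C@H](O[Si](c3ccccc3)(c4ccccc4)C(C)(C)C)CCC)CCCc2o1 | intermediate
15 | (S)-N-[(1S)-1-{(4S)-4-[(5R)-5-(tert-butyldiphenylsilyloxy)octyl]-4,5,6,7-tetrahydro-1-benzofuran-2-yl}ethyl]-2-methylpropane-2-sulfinamide | CC(C)(C)[S@](=O)N[C@@H](C)c1cc2[C@@H](CCCC[C@H](O[Si](c3ccccc3)(c4ccccc4)C(C)(C)C)CCC)CCCc2o1 | intermediate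
16 | (1S)-1-{(4S)-4-[(5R)-5-(tert-butyldiphenylsilyloxy)octyl]-4,5,6,7-tetrahydro-1-benzofuran-2-yl}ethanamine hydrochloride | Cl.N[C@@H](C)c1cc2[C@@H](CCCC[C@H](O[Si](c3ccccc3)(c4ccccc4)C(C)(C)C)CCC)CCCc2o1 | intermediate
17 | benzyl N-[(1S)-1-{(4S)-4-[(5R)-5-(tert-butyldiphenylsilyloxy)octyl]-4,5,6,7-tetrahydro-1-benzofuran-2-yl}ethyl]carbamate | O=C(OCc1ccccc1)N[C@@H](C)c1cc2[C@@H](CCCC[C@H](O[Si](c3ccccc3)(c4ccccc4)C(C)(C)C)CCC)CCCc2o1 | intermediate
18 | benzyl (2S,5S)-8a-hydroxy-2-methyl-3-oxo-5-[(5R)-5-(tert-butyldiphenylsilyloxy)octyl]-3,5,6,7,8,8a-hexahydroquinoline-1(2H)-carboxylate (C8a epimers) | O=C1C=C2[C@@H](CCCC[C@H](O[Si](c3ccccc3)(c4ccccc4)C(C)(C)C)CCC)CCCC2(O)N(C(=O)OCc5ccccc5)[C@H]1C | intermediate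
19 | benzyl (2S,5S,8aR)-2-methyl-3-oxo-5-[(5R)-5-(tert-butyldiphenylsilyloxy)octyl]-3,5,6,7,8,8a-hexahydroquinoline-1(2H)-carboxylate | O=C1C=C2[C@@H](CCCC[C@H](O[Si](c3ccccc3)(c4ccccc4)C(C)(C)C)CCC)CCC[C@H]2N(C(=O)OCc5ccccc5)[C@H]1C | intermediate
20 | (2S,4aS,5S,8aR)-2-methyl-5-[(5R)-5-(tert-butyldiphenylsilyloxy)octyl]octahydroquinolin-3(2H)-one | O=C1C[C@H]2[C@@H](CCCC[C@H](O[Si](c3ccccc3)(c4ccccc4)C(C)(C)C)CCC)CCC[C@H]2N[C@H]1C | intermediate
21 | (2R,4aS,5S,8aR)-2-methyl-5-[(5R)-5-(tert-butyldiphenylsilyloxy)octyl]octahydroquinolin-3(2H)-one | O=C1C[C@H]2[C@@H](CCCC[C@H](O[Si](c3ccccc3)(c4ccccc4)C(C)(C)C)CCC)CCC[C@H]2N[C@@H]1C | intermediate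
22 | (2R,3R,4aS,5S,8aR)-2-methyl-5-[(5R)-5-(tert-butyldiphenylsilyloxy)octyl]decahydroquinolin-3-ol | O[C@@H]1C[C@H]2[C@@H](CCCC[C@H](O[Si](c3ccccc3)(c4ccccc4)C(C)(C)C)CCC)CCC[C@H]2N[C@@H]1C | intermediate
23 | tert-butyl (2R,3R,4aS,5S,8aR)-3-hydroxy-2-methyl-5-[(5R)-5-(tert-butyldiphenylsilyloxy)octyl]octahydroquinoline-1(2H)-carboxylate | O[C@@H]1C[C@H]2[C@@H](CCCC[C@H](O[Si](c3ccccc3)(c4ccccc4)C(C)(C)C)CCC)CCC[C@H]2N(C(=O)OC(C)(C)C)[C@@H]1C | intermediate
24 | (2E,4E)-octa-2,4-dienal | CCC/C=C/C=C/C=O | starting material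
25 | (2E,4E)-octa-2,4-dienoic acid | CCC/C=C/C=C/C(=O)O | intermediate
26 | (2E,4E)-octa-2,4-dienoic 2,4,6-trichlorobenzoic anhydride | CCC/C=C/C=C/C(=O)OC(=O)c1c(Cl)cc(Cl)cc1Cl | intermediate
27 | tert-butyl (2R,3R,4aS,5S,8aR)-2-methyl-3-[(2E,4E)-octa-2,4-dienoyloxy]-5-[(5R)-5-(tert-butyldiphenylsilyloxy)octyl]octahydroquinoline-1(2H)-carboxylate | CCC/C=C/C=C/C(=O)O[C@@H]1C[C@H]2[C@@H](CCCC[C@H](O[Si](c3ccccc3)(c4ccccc4)C(C)(C)C)CCC)CCC[C@H]2N(C(=O)OC(C)(C)C)[C@@H]1C | intermediate
28 | (2R,3R,4aS,5S,8aR)-2-methyl-5-[(5R)-5-(tert-butyldiphenylsilyloxy)octyl]decahydroquinolin-3-yl (2E,4E)-octa-2,4-dienoate trifluoroacetate salt | CCC/C=C/C=C/C(=O)O[C@@H]1C[C@H]2[C@@H](CCCC[C@H](O[Si](c3ccccc3)(c4ccccc4)C(C)(C)C)CCC)CCC[C@H]2N[C@@H]1C.OC(=O)C(F)(F)F | intermediate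
29 | (2R,3R,4aS,5S,8aR)-5-[(5R)-5-hydroxyoctyl]-2-methyldecahydroquinolin-3-yl (2E,4E)-octa-2,4-dienoate | CCC/C=C/C=C/C(=O)O[C@@H]1C[C@H]2[C@@H](CCCC[C@H](O)CCC)CCC[C@H]2N[C@@H]1C | target

**Summary**

Total step count: 16. Longest linear sequence: 13 steps (1, 2, 4, 5, 7, 8, 9, 10, 11, 12, 13, 15, 16).

**Steps most likely to fail**

Step 11. The free α-amino ketone may self-condense or oxidise in air while it is being equilibrated, or the equilibration at C2 may stop short.

Step 5. The cationic iridium hydride may discriminate the two faces of the trisubstituted alkene poorly, or may isomerise it toward the aromatic benzofuran before reduction. The fallback sets out from 4 and comes back at 9; it makes the C5 centre by conjugate addition instead of hydrogenation. Hydrozirconation of 4 with Cp2Zr(H)Cl gives chlorobis(cyclopentadienyl)[(5R)-5-(tert-butyldiphenylsilyloxy)octyl]zirconium F1. F1 is added to cyclohex-2-en-1-one with CuOTf and a chiral phosphoramidite ligand in the presence of Me3SiCl and should give the silyl enol ether {[(3S)-3-[(5R)-5-(tert-butyldiphenylsilyloxy)octyl]cyclohex-1-en-1-yl]oxy}trimethylsilane F2. MeLi liberates the regiodefined lithium enolate F3, and allyl iodide alkylates it trans to the chain to give (2R,3S)-2-allyl-3-[(5R)-5-(tert-butyldiphenylsilyloxy)octyl]cyclohexan-1-one F4. Lemieux–Johnson cleavage (OsO4 cat., NaIO4) gives the keto aldehyde 2-{(1R,2S)-2-[(5R)-5-(tert-butyldiphenylsilyloxy)octyl]-6-oxocyclohexyl}acetaldehyde F5, and Paal–Knorr cyclodehydration (TsOH cat., toluene) closes the furan to 9.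

Step 9. The peracid may over-oxidise the enedione, or the acidic medium may epimerise C2 before the hemiaminal has closed. The fallback sets out from 17 and comes back at 18; it separates oxidation from ring closure. Clauson-Kaas-type oxidation with Br2 in MeOH/NaHCO3 at −40 °C gives the 2,5-dimethoxy-2,5-dihydrofuran benzyl N-[(1S)-1-{(4S)-2,7a-dimethoxy-4-[(5R)-5-(tert-butyldiphenylsilyloxy)octyl]-2,4,5,6,7,7a-hexahydro-1-benzofuran-2-yl}ethyl]carbamate F6. Mild hydrolysis of F6 (PPTS, acetone/H2O) unmasks the cis-enedione, which closes to 18.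

Further compounds
F1 | step 5 | chlorobis(cyclopentadienyl)[(5R)-5-(tert-butyldiphenylsilyloxy)octyl]zirconium | Cl[Zr](CCCC[C@H](O[Si](c1ccccc1)(c1ccccc1)C(C)(C)C)CCC)(C1C=CC=C1)C1C=CC=C1
F2 | step 5 | {[(3S)-3-[(5R)-5-(tert-butyldiphenylsilyloxy)octyl]cyclohex-1-en-1-yl]oxy}trimethylsilane | C[Si](C)(C)OC1=C[C@@H](CCCC[C@H](O[Si](c2ccccc2)(c2ccccc2)C(C)(C)C)CCC)CCC1
F3 | step 5 | lithium (3S)-3-[(5R)-5-(tert-butyldiphenylsilyloxy)octyl]cyclohex-1-en-1-olate | [Li]OC1=C[C@@H](CCCC[C@H](O[Si](c2ccccc2)(c2ccccc2)C(C)(C)C)CCC)CCC1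
F4 | step 5 | (2R,3S)-2-allyl-3-[(5R)-5-(tert-butyldiphenylsilyloxy)octyl]cyclohexan-1-one | C=CC[C@@H]1[C@@H](CCCC[C@H](O[Si](c2ccccc2)(c2ccccc2)C(C)(C)C)CCC)CCCC1=O
F5 | step 5 | 2-{(1R,2S)-2-[(5R)-5-(tert-butyldiphenylsilyloxy)octyl]-6-oxocyclohexyl}acetaldehyde | O=CC[C@@H]1[C@@H](CCCC[C@H](O[Si](c2ccccc2)(c2ccccc2)C(C)(C)C)CCC)CCCC1=O
F6 | step 9 | benzyl N-[(1S)-1-{(4S)-2,7a-dimethoxy-4-[(5R)-5-(tert-butyldiphenylsilyloxy)octyl]-2,4,5,6,7,7a-hexahydro-1-benzofuran-2-yl}ethyl]carbamate | COC1(C=C2[C@@H](CCCC[C@H](O[Si](c3ccccc3)(c4ccccc4)C(C)(C)C)CCC)CCCC2(OC)O1)[C@H](C)NC(=O)OCc1ccccc1
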